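Ring B (cyclopentane Cq–Cc–Cb–Ca–P2; Cq is the spiro carbon shared with cyclohexenedione ring A, Cc carries the isopropyl group, P2 is pinane C2) is cut at Ca–P2. The feature exploited is the tertiary P2–H bond of a cis-pinane: hydrogenation places it on the face opposite the gem-dimethyl bridge, where Ca sits in the target. A rhodium carbenoid at Ca, generated from an acyclic α-diazo-β-keto ester (ketone Cb, methyl ester on Cq, cis-pinan-2-yl on Cq, isopropyl on Cc, both stereocentres set by an Ireland–Claisen rearrangement), inserts into this bond with retention, closing ring B and creating the quaternary spiro centre P2 in one operation. Ring A is annulated last.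

Key step: step 11

Atom labels: ring B is Cq–Cc–Cb–Ca–P2 and ring A is Cq–Ct–Cv–Cw–Cx–Cy. Cq is the spiro carbon common to both rings, Ct the carbonyl carbon between Cq and the methyl-bearing carbon Cv, Cw the methoxy-bearing carbon, Cx the CMe2 carbon, and Cy the carbonyl carbon between Cx and Cq. P2 and P3 are C2 and C3 of the pinane.

Remark on the chemistry: formaldehyde is charged as paraformaldehyde, and (+)-β-pinene and methyl diazoacetate are taken as purchased; the Cq configuration of the key-step precursor does not reach the target (Cq is enolised in step 20), but it is made with pinanyl and isopropyl anti so that Cc, which is epimerisable next to the Cb ketone, already sits in its stable trans arrangement on ring B.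

Step 1
Reactants: 1 (+)-β-pinene; 2 formaldehyde (charged as paraformaldehyde)
Product: 3 (+)-nopol
Conditions: (CH2O)n, neat, 180 °C, sealed tube
Reagents that add atoms: none
Why: Thermal carbonyl-ene (Prins-type) reaction in which the exocyclic methylene attacks formaldehyde while the allylic C3–H is transferred, so the double bond moves to C2=C3 and neither bridgehead stereocentre is touched.

Step 2
Reactants: 3 (+)-nopol
Product: 4 cis-dihydronopol
Conditions: H2 (1 atm), PtO2, EtOAc, rt
Reagents that add atoms: none
Why: Heterogeneous catalytic hydrogenation should deliver both hydrogens from the face opposite the gem-dimethyl bridge, which sets P2 with its hydrogen anti and its side chain syn to that bridge (cis-pinane series).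

Step 3
Reactants: 4 cis-dihydronopol
Product: 6 (cis-pinan-2-yl)acetic acid, via aldehyde 5 (not isolated)
Conditions: TEMPO (cat.), PhI(OAc)2, MeCN/H2O, rt
Reagents that add atoms: water, O
Why: Nitroxyl-catalysed oxidation (oxoammonium cycle with PhI(OAc)2 as terminal oxidant) should take the primary alcohol to the aldehyde and, through its hydrate, to the acid without affecting the tertiary C–H bonds.

Step 4
Reactants: 7 (E)-5-methylhex-3-en-2-one
Product: 8 (2R,3E)-5-methylhex-3-en-2-ol
Conditions: (S)-2-methyl-CBS-oxazaborolidine (10 mol%), catecholborane, toluene, −78 °C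
Reagents that add atoms: none
Why: Corey–Bakshi–Shibata reduction, in which the (S)-oxazaborolidine binds the ketone with the alkenyl group as the large substituent and directs 1,2-hydride delivery to the face that gives the (R)-carbinol, as with aryl methyl ketones.

Step 5
Reactants: 6 (cis-pinan-2-yl)acetic acid; 8 (2R,3E)-5-methylhex-3-en-2-ol
Product: 9 (2R,3E)-5-methylhex-3-en-2-yl (cis-pinan-2-yl)acetate
Conditions: DCC, DMAP (cat.), CH2Cl2, 0 °C → rt
Reagents that add atoms: none
Why: Steglich esterification (carbodiimide activation, DMAP acyl transfer) should join the unhindered acid to the secondary allylic alcohol without touching its stereocentre or the olefin geometry.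

Step 6
Reactants: 9 (2R,3E)-5-methylhex-3-en-2-yl (cis-pinan-2-yl)acetate
Product: 13 (2S,3S,4E)-2-(cis-pinan-2-yl)-3-(propan-2-yl)hex-4-enoic acid, via lithium enolate 10 (not isolated), via silyl ketene acetal 11 (not isolated), via silyl ester 12 (not isolated)
Conditions: LiN(iPr)2, THF, −78 °C; Me3SiCl, −78 °C → 50 °C; 1 M HCl
Reagents that add atoms: none
Why: Ireland–Claisen rearrangement: kinetic deprotonation in THF should give the enolate with the pinanyl-bearing substituent trans to O–Li, and its silyl ketene acetal should rearrange through a chair in which the carbinol methyl group is equatorial, so that the (R)-carbinol centre is relayed to Cq and Cc (2S,3S; pinanyl and isopropyl anti) and the new olefin is E.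

Step 7
Reactants: 13 (2S,3S,4E)-2-(cis-pinan-2-yl)-3-(propan-2-yl)hex-4-enoic acid
Product: 14 methyl (2S,3S,4E)-2-(cis-pinan-2-yl)-3-(propan-2-yl)hex-4-enoate
Conditions: MeI, K2CO3, DMF, rt
Reagents that add atoms: iodomethane, CI
Why: SN2 O-alkylation of the carboxylate, which is insensitive to the bulk around the acyl carbon, should give the methyl ester that serves as the Cq substituent without a C–H bond of its own within reach of the later carbenoid.

Step 8
Reactants: 14 methyl (2S,3S,4E)-2-(cis-pinan-2-yl)-3-(propan-2-yl)hex-4-enoate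
Product: 16 methyl (2S,3R)-2-(cis-pinan-2-yl)-3-formyl-4-methylpentanoate, via ozonide 15 (not isolated)
Conditions: O3, CH2Cl2, −78 °C; PPh3, −78 °C → rt
Reagents that add atoms: ozone, [O-][O+]=O
Why: Ozonolysis with reductive work-up should cleave the only C=C bond and unveil the Cb aldehyde under cold, neutral conditions that leave the α-stereocentre Cc alone.

Step 9
Reactants: 16 methyl (2S,3R)-2-(cis-pinan-2-yl)-3-formyl-4-methylpentanoate; 17 methyl diazoacetate
Product: 18 dimethyl (2S,3R)-2-(cis-pinan-2-yl)-4-oxo-3-(propan-2-yl)hexanedioate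
Conditions: SnCl2 (10 mol%), CH2Cl2, rt
Reagents that add atoms: none
Why: Roskamp homologation, in which the diazo carbon adds to the SnCl2-activated aldehyde and a 1,2-hydride shift with loss of N2 gives the β-keto ester directly under non-basic conditions that should not epimerise Cc.

Step 10
Reactants: 18 dimethyl (2S,3R)-2-(cis-pinan-2-yl)-4-oxo-3-(propan-2-yl)hexanedioate
Product: 19 dimethyl (4R,5S)-2-diazo-3-oxo-4-(propan-2-yl)-5-(cis-pinan-2-yl)hexanedioate
Conditions: 4-acetamidobenzenesulfonyl azide, Et3N, MeCN, 0 °C → rt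
Reagents that add atoms: 4-acetamidobenzenesulfonyl azide, CC(=O)Nc1ccc(cc1)S(=O)(=O)N=[N+]=[N-]
Why: Regitz diazo transfer to the doubly activated methylene Ca, the only position acidic enough to be deprotonated by triethylamine.

Step 11
Reactants: 19 dimethyl (4R,5S)-2-diazo-3-oxo-4-(propan-2-yl)-5-(cis-pinan-2-yl)hexanedioate
Product: 21 spiro cyclopentanone β-keto ester, via rhodium carbenoid 20 (not isolated)
Conditions: Rh2(OAc)4 (1 mol%), CH2Cl2, 40 °C, slow addition of 19
Reagents that add atoms: none
Why: Rh2(OAc)4 (divalent rhodium) should expel N2 from 19 to give the electrophilic carbenoid 20 at Ca, which inserts into the tertiary P2–H bond through a concerted three-centre transition state; the closest known reaction type is the intramolecular 1,5 C–H insertion of α-diazo-β-keto esters that gives 2-alkoxycarbonylcyclopentanones. Ring B closes as a five-membered ring by 1,5-insertion through a chair-like array of Ca, Cb, Cc, Cq, P2 and H in which the isopropyl group on Cc and the ester on Cq are both pseudo-equatorial. P2 becomes the quaternary spiro stereocentre with retention, so Ca takes the place of the hydrogen that step 2 put anti to the gem-dimethyl bridge, while Ca itself is an enolisable β-keto ester carbon that is left undefined and erased in step 12. The step needs site selectivity for P2–H over the six primary C–H bonds of the isopropyl methyl groups, which are also 1,5, and over capture of the carbenoid by the Cq ester carbonyl. The substrate secures this because the electrophilic carbenoid prefers the electron-rich tertiary C–H bond, every other tertiary or secondary C–H bond is 1,4 or 1,6, and an ester carbonyl is a poor partner for a six-membered carbonyl ylide. The methyl ester on Cq lowers the hydridic character of the neighbouring P2–H bond somewhat but was kept because, unlike an ether or acetal at that carbon, it offers no C–H bond of its own in 1,5 position.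

Step 12
Reactants: 21 spiro cyclopentanone β-keto ester
Product: 22 spiro keto ester (Ca ester removed)
Conditions: LiCl, H2O (2 equiv), DMSO, 140 °C
Reagents that add atoms: none
Why: Krapcho dealkoxycarbonylation, in which chloride demethylates the β-keto ester and the β-keto carboxylate loses CO2 while the isolated Cq ester is not activated for this pathway, and any epimerisation at Cc should converge on the trans isomer already in hand.

Step 13
Reactants: 22 spiro keto ester
Product: 23 dithiolane of 22
Conditions: HS(CH2)2SH, BF3·OEt2, CH2Cl2, 0 °C → rt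
Reagents that add atoms: ethane-1,2-dithiol, SCCS
Why: Lewis-acid-promoted thioketalisation of the cyclopentanone carbonyl Cb, to which the methyl ester is inert.

Step 14
Reactants: 23 dithiolane of 22
Product: 24 methyl ester with Cb as CH2
Conditions: Raney Ni, EtOH, reflux
Reagents that add atoms: none
Why: Mozingo reduction, in which Raney Ni hydrogenolyses both C–S bonds and leaves Cb as CH2, after which Cc can no longer epimerise.

Step 15
Reactants: 24 methyl ester with Cb as CH2
Product: 25 primary alcohol (hydroxymethyl group on Cq)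
Conditions: LiAlH4, THF, 0 °C → reflux
Reagents that add atoms: none
Why: Aluminium hydride reduction of the hindered ester to the primary alcohol, with no other reducible group present.

Step 16
Reactants: 25 primary alcohol (hydroxymethyl group on Cq)
Product: 26 aldehyde on Cq
Conditions: Dess–Martin periodinane, CH2Cl2, rt
Reagents that add atoms: none
Why: Dess–Martin oxidation should give the aldehyde under neutral conditions, and the configuration at Cq is of no consequence because Cq is enolised in step 20.

Step 17
Reactants: 27 methyl isobutyrate; 28 propanoyl chloride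
Product: 30 methyl 2,2-dimethyl-3-oxopentanoate, via lithium enolate 29 (not isolated)
Conditions: LiN(iPr)2, THF, −78 °C; enolate added to 28, −78 °C → rt
Reagents that add atoms: none
Why: C-acylation of a fully substituted ester enolate by an acid chloride (crossed Claisen-type acylation, inverse addition) should give the β-keto ester whose only enolisable position is the ethyl CH2.

Step 18
Reactants: 30 methyl 2,2-dimethyl-3-oxopentanoate; 26 aldehyde on Cq
Product: 32 aldol adduct, via lithium enolate 31 (not isolated)
Conditions: LiN(iPr)2, THF, −78 °C; then 26, −78 °C; aq NH4Cl at −78 °C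
Reagents that add atoms: none
Why: Directed aldol addition of the kinetic lithium enolate of the ethyl ketone to the hindered but reactive aldehyde, which forms the Ct–Cv bond and creates stereocentres at Ct and Cv that are lost again in steps 19 and 20, the cold quench keeping the aldolate from closing onto the ester.

Step 19
Reactants: 32 aldol adduct
Product: 33 diketo ester
Conditions: Dess–Martin periodinane, CH2Cl2, rt
Reagents that add atoms: none
Why: Dess–Martin oxidation of the β-hydroxy ketone to the 1,3-diketone, which places the Ct and Cw carbonyl groups on either side of Cv.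

Step 20
Reactants: 33 diketo ester
Product: 35 ring-A trione, via dilithium dianion 34 (not isolated)
Conditions: LiN(iPr)2 (2.5 equiv), THF, −78 → 0 °C; aq HCl
Reagents that add atoms: none
Why: Dieckmann-type intramolecular acylation of a β-diketone dianion, in which the second equivalent of base removes Cq–H and the terminal carbanion should attack the Cy ester (6-exo-trig) on the face of ring B away from the adjacent isopropyl group, placing Cy trans and Ct cis to that group as in the target while the product is held as its enolate against retro-Claisen cleavage.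

Step 21
Reactants: 35 ring-A trione
Product: 36 target CNP0307059.1
Conditions: Me2SO4, K2CO3, acetone, reflux
Reagents that add atoms: dimethyl sulfate, COS(=O)(=O)OC
Why: O-alkylation of the potassium enolate of the vinylogous acid by a hard methylating agent should occur at the oxygen on Cw beside CMe2, because the oxygen on Ct is buried between the spiro centre, the isopropyl group and the pinane CH2 (P3).

Compound list

1 | (+)-β-pinene, (1R,5R)-6,6-dimethyl-2-methylidenebicyclo[3.1.1]heptane | C=C1CC[C@@H]2C[C@H]1C2(C)C | starting material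
2 | formaldehyde, charged as its solid polymer paraformaldehyde | C=O | starting material
3 | (+)-nopol, 2-[(1S,5R)-6,6-dimethylbicyclo[3.1.1]hept-2-en-2-yl]ethan-1-ol | OCCC1=CC[C@@H]2C[C@H]1C2(C)C | intermediate
4 | cis-dihydronopol, 2-[(1R,2R,5R)-6,6-dimethylbicyclo[3.1.1]heptan-2-yl]ethan-1-ol (side chain syn, C2–H anti to the gem-dimethyl bridge) | OCC[C@H]1CC[C@@H]2C[C@H]1C2(C)C | intermediate
5 | [(1R,2R,5R)-6,6-dimethylbicyclo[3.1.1]heptan-2-yl]acetaldehyde | O=CC[C@H]1CC[C@@H]2C[C@H]1C2(C)C | intermediate (not isolated)
6 | (cis-pinan-2-yl)acetic acid, [(1R,2R,5R)-6,6-dimethylbicyclo[3.1.1]heptan-2-yl]acetic acid | OC(=O)C[C@H]1CC[C@@H]2C[C@H]1C2(C)C | intermediate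
7 | (E)-5-methylhex-3-en-2-one | CC(=O)/C=C/C(C)C | starting material
8 | (2R,3E)-5-methylhex-3-en-2-ol | C[C@@H](O)/C=C/C(C)C | intermediate
9 | (2R,3E)-5-methylhex-3-en-2-yl [(1R,2R,5R)-6,6-dimethylbicyclo[3.1.1]heptan-2-yl]acetate | CC(C)/C=C/[C@@H](C)OC(=O)C[C@H]1CC[C@@H]2C[C@H]1C2(C)C | intermediate
10 | lithium enolate of 9 (pinanyl group trans to O–Li) | [Li]O/C(O[C@H](C)/C=C/C(C)C)=C/[C@H]1CC[C@@H]2C[C@H]1C2(C)C | intermediate (not isolated)
11 | trimethylsilyl ketene acetal of 9 (pinanyl group trans to OSiMe3) | C[Si](C)(C)O/C(O[C@H](C)/C=C/C(C)C)=C/[C@H]1CC[C@@H]2C[C@H]1C2(C)C | intermediate (not isolated)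
12 | trimethylsilyl ester of 13 | C[Si](C)(C)OC(=O)[C@@H]([C@H]1CC[C@@H]2C[C@H]1C2(C)C)[C@@H](C(C)C)/C=C/C | intermediate (not isolated)
13 | (2S,3S,4E)-2-[(1R,2S,5R)-6,6-dimethylbicyclo[3.1.1]heptan-2-yl]-3-(propan-2-yl)hex-4-enoic acid (C2 = Cq, C3 = Cc) | OC(=O)[C@@H]([C@H]1CC[C@@H]2C[C@H]1C2(C)C)[C@@H](C(C)C)/C=C/C | intermediate
14 | methyl (2S,3S,4E)-2-[(1R,2S,5R)-6,6-dimethylbicyclo[3.1.1]heptan-2-yl]-3-(propan-2-yl)hex-4-enoate | COC(=O)[C@@H]([C@H]1CC[C@@H]2C[C@H]1C2(C)C)[C@@H](C(C)C)/C=C/C | intermediate
15 | ozonide (1,2,4-trioxolane) of 14 | COC(=O)[C@@H]([C@H]1CC[C@@H]2C[C@H]1C2(C)C)[C@@H](C(C)C)C1OOC(C)O1 | intermediate (not isolated)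
16 | methyl (2S,3R)-2-[(1R,2S,5R)-6,6-dimethylbicyclo[3.1.1]heptan-2-yl]-3-formyl-4-methylpentanoate (CHO = Cb) | COC(=O)[C@@H]([C@H]1CC[C@@H]2C[C@H]1C2(C)C)[C@@H](C(C)C)C=O | intermediate
17 | methyl diazoacetate | COC(=O)C=[N+]=[N-] | starting material
18 | dimethyl (2S,3R)-2-[(1R,2S,5R)-6,6-dimethylbicyclo[3.1.1]heptan-2-yl]-4-oxo-3-(propan-2-yl)hexanedioate | COC(=O)[C@@H]([C@H]1CC[C@@H]2C[C@H]1C2(C)C)[C@@H](C(C)C)C(=O)CC(=O)OC | intermediate
19 | cis-pinanyl α-diazo-β-keto ester, dimethyl (4R,5S)-2-diazo-5-[(1R,2S,5R)-6,6-dimethylbicyclo[3.1.1]heptan-2-yl]-3-oxo-4-(propan-2-yl)hexanedioate (C2 = Ca, C3 = Cb, C4 = Cc, C5 = Cq) | [C@H](C(=O)OC)([C@H]1CC[C@@H]2C[C@H]1C2(C)C)[C@@H](C(C)C)C(=O)C(=[N+]=[N-])C(=O)OC | intermediate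
20 | rhodium carbenoid at Ca derived from 19 (Rh stands for the Rh2(OAc)4 unit) | [C@H](C(=O)OC)([C@H]1CC[C@@H]2C[C@H]1C2(C)C)[C@@H](C(C)C)C(=O)C(=[Rh])C(=O)OC | intermediate (not isolated)
21 | spiro cyclopentanone β-keto ester, dimethyl 4'-oxo-3'-(propan-2-yl)spiro[6,6-dimethylbicyclo[3.1.1]heptane-2,1'-cyclopentane]-2',5'-dicarboxylate (C1' = P2, C2' = Cq, C3' = Cc, C4' = Cb, C5' = Ca; bridgeheads as in 1; C5' anti and C2' syn to the gem-dimethyl bridge; 2'-ester on the bridgehead-C1 side of ring B, trans to the 3'-isopropyl group on the pinane-C3 side; C5' undefined) | [C@@H]2(C(=O)OC)[C@@H](C(C)C)C(=O)C(C(=O)OC)[C@@]21CC[C@@H]2C[C@H]1C2(C)C | intermediate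
22 | methyl 4'-oxo-3'-(propan-2-yl)spiro[6,6-dimethylbicyclo[3.1.1]heptane-2,1'-cyclopentane]-2'-carboxylate (configuration as in 21) | [C@@H]2(C(=O)OC)[C@@H](C(C)C)C(=O)C[C@@]21CC[C@@H]2C[C@H]1C2(C)C | intermediate
23 | 1,3-dithiolane of 22 at C4' (Cb) | [C@@H]2(C(=O)OC)[C@@H](C(C)C)C3(SCCS3)C[C@@]21CC[C@@H]2C[C@H]1C2(C)C | intermediate
24 | methyl 3'-(propan-2-yl)spiro[6,6-dimethylbicyclo[3.1.1]heptane-2,1'-cyclopentane]-2'-carboxylate (configuration as in 21) | [C@@H]2(C(=O)OC)[C@@H](C(C)C)CC[C@@]21CC[C@@H]2C[C@H]1C2(C)C | intermediate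
25 | [3'-(propan-2-yl)spiro[6,6-dimethylbicyclo[3.1.1]heptane-2,1'-cyclopentan]-2'-yl]methanol (configuration as in 24; hydroxymethyl group on Cq) | [C@@H]2(CO)[C@@H](C(C)C)CC[C@@]21CC[C@@H]2C[C@H]1C2(C)C | intermediate
26 | 3'-(propan-2-yl)spiro[6,6-dimethylbicyclo[3.1.1]heptane-2,1'-cyclopentane]-2'-carbaldehyde (configuration as in 24; CHO = future Ct) | [C@@H]2(C=O)[C@@H](C(C)C)CC[C@@]21CC[C@@H]2C[C@H]1C2(C)C | intermediate
27 | methyl isobutyrate (methyl 2-methylpropanoate) | COC(=O)C(C)C | starting material
28 | propanoyl chloride | CCC(=O)Cl | starting material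
29 | lithium enolate of 27 | COC(O[Li])=C(C)C | intermediate (not isolated)
30 | methyl 2,2-dimethyl-3-oxopentanoate | CCC(=O)C(C)(C)C(=O)OC | intermediate
31 | lithium enolate of 30 at C4 | CC=C(O[Li])C(C)(C)C(=O)OC | intermediate (not isolated)
32 | aldol adduct, methyl 5-hydroxy-2,2,4-trimethyl-3-oxo-5-(spiro-2'-yl)pentanoate (spiro unit as in 26; C4 and C5 mixtures) | [C@@H]2(C(O)C(C)C(=O)C(C)(C)C(=O)OC)[C@@H](C(C)C)CC[C@@]21CC[C@@H]2C[C@H]1C2(C)C | intermediate
33 | diketo ester, methyl 2,2,4-trimethyl-3,5-dioxo-5-(spiro-2'-yl)pentanoate (C5 = Ct, C4 = Cv, C3 = Cw, C2 = Cx, C1 = Cy) | [C@@H]2(C(=O)C(C)C(=O)C(C)(C)C(=O)OC)[C@@H](C(C)C)CC[C@@]21CC[C@@H]2C[C@H]1C2(C)C | intermediate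
34 | dilithium dianion of 33 (enolised at Cv and Cq) | C2(=C(O[Li])C(C)=C(O[Li])C(C)(C)C(=O)OC)[C@@H](C(C)C)CC[C@@]21CC[C@@H]2C[C@H]1C2(C)C | intermediate (not isolated)
35 | ring-A trione (O-demethyl target, drawn as the triketone, expected as its enol): 4,4,6-trimethylcyclohexane-1,3,5-trione spiro at C2 (Cq) to ring B; Cy carbonyl trans and Ct carbonyl cis to the isopropyl group | O=C1C(C)C(=O)[C@@]2(C(=O)C1(C)C)[C@@H](C(C)C)CC[C@@]21CC[C@@H]2C[C@H]1C2(C)C | intermediate
36 | CNP0307059.1: 5-methoxy-4,6,6-trimethylcyclohex-4-ene-1,3-dione spiro at C2 (Cq) to the 3'-isopropylcyclopentane ring B, itself spiro at P2 to the 6,6-dimethylbicyclo[3.1.1]heptane | COC1=C(C)C(=O)[C@@]2(C(=O)C1(C)C)[C@@H](C(C)C)CC[C@@]21CC[C@@H]2C[C@H]1C2(C)C | target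

Total step count: 21. Longest linear sequence: 19 steps (steps 1–3, 5–16 and 18–21, from 1 to 36); steps 4 and 17 make the two side fragments.

Steps most likely to fail

Step 11. The carbenoid may be diverted before it reaches P2–H: the ester on Cq lies β to that bond and slows hydride-like transfer, so insertion into the isopropyl methyl groups, trapping by the ester carbonyl or carbene dimerisation can take over. The fallback changes the substrate design, not the catalyst. The carboxyl carbon on Cq is carried through the ring closure at the alcohol oxidation level as a pivalate; an acyloxy-bearing CH2 is deactivated toward electrophilic carbenoids and leaves no carbonyl within reach of Ca. Setting out from acid 13, LiAlH4 in THF would give the primary alcohol F1, and pivaloyl chloride in pyridine the pivalate F2. Ozonolysis as in step 8 then gives the aldehyde F3, Roskamp homologation with 17 the β-keto ester F4, and diazo transfer the diazo compound F5. Rh2(OAc)4 should now close ring B to the spiro β-keto ester F6. Krapcho dealkoxycarbonylation gives the spiro ketone F7, thioketalisation the dithiolane F8 and Raney Ni the deoxygenated pivalate F9. LiAlH4 cleaves the pivalate and the route is rejoined at alcohol 25.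

Step 20. Acyl substitution at the neopentyl-type Cy ester by the hindered tertiary carbanion at Cq may be slow, so that O-acylation to an enol lactone or retro-Claisen cleavage by the liberated methoxide competes, and face selectivity at Cq may be incomplete. The fallback closes the Cq–Cy bond by aldol addition to an aldehyde instead. Setting out from aldol adduct 32, LiAlH4 would give the triol F10 and exhaustive Dess–Martin oxidation the diketo aldehyde F11. Two equivalents of LiN(iPr)2 at −78 °C, the first consumed at once by the acidic Cv–H, generate the same dianion at Cv and Cq, which adds to the non-enolisable aldehyde to give the hydroxy dione F12. Dess–Martin oxidation of the Cy carbinol rejoins the route at trione 35.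

Step 21. Kinetic alkylation may take place in part at the oxygen on Ct or at carbon Cv, which would erode regioselectivity. The fallback replaces enolate alkylation by acid-catalysed, equilibrating enol ether formation. Setting out from trione 35, MeOH, HC(OMe)3 and TsOH (cat.) at reflux let the two vinylogous esters equilibrate, and the isomer with the methoxy group beside the less congested CMe2 carbon, target 36, should accumulate; no new compound is made (F0).

Further compounds

F1 | step 11 | (2S,3S,4E)-2-(cis-pinan-2-yl)-3-(propan-2-yl)hex-4-en-1-ol (configuration as in 13) | OC[C@@H]([C@H]1CC[C@@H]2C[C@H]1C2(C)C)[C@@H](C(C)C)/C=C/C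
F2 | step 11 | pivalate of F1 | CC(C)(C)C(=O)OC[C@@H]([C@H]1CC[C@@H]2C[C@H]1C2(C)C)[C@@H](C(C)C)/C=C/C
F3 | step 11 | aldehyde from F2 (CHO at Cb; pivaloyloxymethyl analogue of 16) | CC(C)(C)C(=O)OC[C@@H]([C@H]1CC[C@@H]2C[C@H]1C2(C)C)[C@@H](C(C)C)C=O
F4 | step 11 | β-keto ester (pivaloyloxymethyl analogue of 18) | CC(C)(C)C(=O)OC[C@@H]([C@H]1CC[C@@H]2C[C@H]1C2(C)C)[C@@H](C(C)C)C(=O)CC(=O)OC
F5 | step 11 | α-diazo-β-keto ester (pivaloyloxymethyl analogue of 19) | CC(C)(C)C(=O)OC[C@@H]([C@H]1CC[C@@H]2C[C@H]1C2(C)C)[C@@H](C(C)C)C(=O)C(=[N+]=[N-])C(=O)OC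
F6 | step 11 | spiro β-keto ester (pivaloyloxymethyl analogue of 21) | [C@@H]2(COC(=O)C(C)(C)C)[C@@H](C(C)C)C(=O)C(C(=O)OC)[C@@]21CC[C@@H]2C[C@H]1C2(C)C
F7 | step 11 | spiro ketone (pivaloyloxymethyl analogue of 22) | [C@@H]2(COC(=O)C(C)(C)C)[C@@H](C(C)C)C(=O)C[C@@]21CC[C@@H]2C[C@H]1C2(C)C
F8 | step 11 | dithiolane of F7 | [C@@H]2(COC(=O)C(C)(C)C)[C@@H](C(C)C)C3(SCCS3)C[C@@]21CC[C@@H]2C[C@H]1C2(C)C
F9 | step 11 | deoxygenated pivalate (pivalate of 25) | [C@@H]2(COC(=O)C(C)(C)C)[C@@H](C(C)C)CC[C@@]21CC[C@@H]2C[C@H]1C2(C)C
F10 | step 20 | triol from reduction of 32 | [C@@H]2(C(O)C(C)C(O)C(C)(C)CO)[C@@H](C(C)C)CC[C@@]21CC[C@@H]2C[C@H]1C2(C)C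
F11 | step 20 | diketo aldehyde (Cy as CHO) | [C@@H]2(C(=O)C(C)C(=O)C(C)(C)C=O)[C@@H](C(C)C)CC[C@@]21CC[C@@H]2C[C@H]1C2(C)C
F12 | step 20 | ring-A hydroxy dione (Cy as carbinol, Cq as in 36) | O=C1C(C)C(=O)[C@@]2(C(O)C1(C)C)[C@@H](C(C)C)CC[C@@]21CC[C@@H]2C[C@H]1C2(C)C
F0 | step 21 | none | none
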